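A rate constant in per molar per hour becomes a clock once a concentration multiplies it, and I reckon these flasks by one such clock.

    starting material + free catalyst ⇌ catalyst intermediate A (K1 = 160 /M, k1 = 930 /M/h)
    coupling partner + catalyst intermediate A → free catalyst + target (k2 = 85 /M/h)
    second substrate + free catalyst ⇌ catalyst intermediate B (K3 = 96 /M, k3 = 7800 /M/h)
    coupling partner + catalyst intermediate B → free catalyst + second product (k4 = 610 /M/h)
    2 starting material → homo dimer (k5 = 0.063 /M/h)
    target ⇌ isomer of the product (K6 = 0.39, k6 = 0.0041 /h)

common to all: starting material 0.50 M; coupling partner 0.500 equiv; free catalyst 0.084 mol%; time 20 h

| flask | second substrate |
|---|---|
| Sunday's | 0.0300 equiv |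
| Thursday's | 0.0600 equiv |
| Friday's | 0.120 equiv |
| Tuesday's | 0.250 equiv |
| Wednesday's | 0.500 equiv |

- a species is counted by the starting material in it: one homo dimer counts as two
- a doubled species enters its step squared and goes two at a time
- "hardly changes" means that all values lie within two and a half points (for a concentration: within two and a half percent of the largest)
- run time (Sunday's): 20 h

- amount of target at the end, in percent of the starting material charged for Sunday's, Thursday's, Friday's, Tuesday's, Wednesday's, in this order
- how the row runs (rises all the way / falls all the way / rises, then falls / hardly changes / falls, then rises)

The flasks differ in their charge of second substrate. The coupling partner charge is half of the starting material charge. Target forms when coupling partner meets catalyst intermediate A, so I start there.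

My first extreme has no second substrate and keeps all the catalyst on catalyst intermediate A for the whole run. I take this as the resting state because the equilibrium constant of step one times [starting material] is 80 at the start of Sunday's flask, far above one. Coupling partner then falls pseudo-first-order:

rate constant of coupling × [catalyst] = 85 /M/h × 4.20 × 10⁻⁴ M = 0.0357 /h

half-life = ln 2 / 0.0357 /h = 19.4 h

I carry this number: the half-life of coupling partner with all catalyst on catalyst intermediate A, the coupling half-life. The run of 20 h lasts about one such half-life. So the ceiling for target plus isomer, in percent of the starting material charged, is:

ceiling = 0.500 × 0.511 = 25.5%

Little of this should pass to isomer, because the forward half-life of target in step six, 170 h, is longer than the run.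

My second extreme is Wednesday's flask, where the second substrate charge matches the coupling partner charge. Suppose each second substrate takes one coupling partner before any target forms. Then the target comes to 0%.

The real Wednesday's flask lies between these. At its start, starting material enters free catalyst at 0.238 times the forward rate of second substrate. That is less than the second substrate's rate, but it is well above zero. So I expect some target, in the lower half of the span. In Sunday's flask the second substrate charge is 6.00% of the coupling partner charge, and at its start the forward rate of starting material into free catalyst is 4.0 times that of second substrate, so I expect a value just under the ceiling. I commit to a row that falls all the way.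

The forecast reads 21.9%, 20.7%, 18.6%, 14.9% and 10%, so that it falls all the way, on the ground that “More second substrate ties up catalyst and consumes coupling partner, so target falls throughout.”

The simulation gives 22.0%, 20.9%, 18.8%, 15.0% and 10.1%: the row falls all the way.

With step three given no rate, Wednesday's flask ends at 23.1% target, under the ceiling of 25.5%. The coupling half-life stretches as catalyst leaves catalyst intermediate A. After 20.0 h, Sunday's flask holds 89.9% of its catalyst there, which makes 21.6 h. Wednesday's flask holds 72.3%, which makes 26.8 h. At that time Wednesday's flask has 15.2% of its coupling partner left, and Sunday's flask has 48.6%.

The constants used here were chosen freely; the flask was simulated.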